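**Strategy.** The C3–O bond is disconnected to a C3–H bond: the ester oxygen is delivered from a tert-butyl carbonate on the hydroxyisopropyl precursor of the isopropenyl group. Step 8, an anodic two-electron oxidation, turns C3–H2 of dihydrofuran ring B into the cation and closes a temporary cis-fused 1,3-dioxan-2-one, fixing the C3 stereocentre from C2 in one operation. It exploits that C3 is benzylic to benzene ring A, with O1 ortho and the C6 oxygen para to C3a, and 1,3-related to the carbinol oxygen. The precursor is the (R)-2-(2-Boc-oxypropan-2-yl)-5-acetyl-6-silyloxy-2,3-dihydrobenzofuran, made by Shi epoxidation and 5-exo cyclisation of a 5-prenylresacetophenone.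

Key step: step 8

Assumption: the L-fructose-derived enantiomer of the Shi ketone is taken to give the (S)-epoxide of an ArCH2CH=C(CH3)2 unit, the mirror image of the (R)-selectivity of the D-fructose-derived ketone; if the sense were the other way, the other ketone enantiomer would be used and nothing else would change.

Locants (O1, C2, C3, C3a, C5, C6, C7a) follow 2,3-dihydro-1-benzofuran numbering throughout.

Step 1
Reactants: 1 2,4-dihydroxyacetophenone
Product: 2 1-(5-bromo-2,4-dihydroxyphenyl)ethan-1-one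
Conditions: Br2 (1.0 equiv), AcOH, 15 °C
Reagents that add atoms: bromine, BrBr
Why: Electrophilic aromatic bromination should go to C5, which is para to the chelated 2-OH, ortho to the 4-OH and less hindered than C3 between the two oxygens, so the site of the later side chain is fixed without ambiguity.

Step 2
Reactants: 2 1-(5-bromo-2,4-dihydroxyphenyl)ethan-1-one
Product: 3 4-acetyl-6-bromo-1,3-phenylene bis(2,2-dimethylpropanoate)
Conditions: tBuCOCl (2.5 equiv), Et3N, 4-(dimethylamino)pyridine (DMAP, cat.), CH2Cl2, 0 °C to rt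
Reagents that add atoms: pivaloyl chloride, CC(C)(C)C(Cl)=O
Why: DMAP-catalysed O-acylation masks both phenols as pivalates, which should tolerate the coupling and the pH 10.5 epoxidation and keep ring A electron-poor so that only the alkene is oxidised in step 4.

Step 3
Reactants: 3 4-acetyl-6-bromo-1,3-phenylene bis(2,2-dimethylpropanoate); 4 tributyl(3-methylbut-2-en-1-yl)stannane
Product: 5 4-acetyl-6-(3-methylbut-2-en-1-yl)-1,3-phenylene bis(2,2-dimethylpropanoate)
Conditions: Pd(PPh3)4 (5 mol%), DMF, 95 °C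
Reagents that add atoms: none
Why: Stille coupling of the aryl bromide with the prenylstannane should give the linear prenylarene, because reductive elimination takes place from the less hindered primary σ-allyl palladium species, and the esters and the ketone are inert.

Step 4
Reactants: 5 4-acetyl-6-(3-methylbut-2-en-1-yl)-1,3-phenylene bis(2,2-dimethylpropanoate)
Product: 6 4-acetyl-6-{[(2S)-3,3-dimethyloxiran-2-yl]methyl}-1,3-phenylene bis(2,2-dimethylpropanoate)
Conditions: L-fructose-derived Shi ketone (1,2:4,5-di-O-isopropylidene-β-L-erythro-2,3-hexodiulo-2,6-pyranose, 0.3 equiv), 2KHSO5·KHSO4·K2SO4, K2CO3, nBu4NHSO4, MeCN/CH2(OMe)2/aq. Na2B4O7 buffer (pH ca. 10.5), 0 °C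
Reagents that add atoms: potassium peroxymonosulfate, [K+].[O-]S(=O)(=O)OO
Why: Shi epoxidation of the trisubstituted alkene by the chiral dioxirane through its spiro transition state should give the (S)-epoxide, which sets the one stereocentre that is carried into C2.

Step 5
Reactants: 6 4-acetyl-6-{[(2S)-3,3-dimethyloxiran-2-yl]methyl}-1,3-phenylene bis(2,2-dimethylpropanoate)
Product: 8 1-[(2R)-6-hydroxy-2-(2-hydroxypropan-2-yl)-2,3-dihydro-1-benzofuran-5-yl]ethan-1-one, via diphenol epoxide 7 (not isolated)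
Conditions: K2CO3 (3 equiv), MeOH, rt to 45 °C; then aq. NH4Cl
Reagents that add atoms: none
Why: Methanolysis of the two aryl pivalates frees the phenoxide ortho to the side chain, which should open the epoxide by base-mediated 5-exo-tet attack at the secondary carbon with inversion, so that the (S)-epoxide becomes (R)-C2, while the other phenol, para to the side chain, cannot reach the epoxide.

Step 6
Reactants: 8 1-[(2R)-6-hydroxy-2-(2-hydroxypropan-2-yl)-2,3-dihydro-1-benzofuran-5-yl]ethan-1-one
Product: 9 1-[(2R)-2-(2-hydroxypropan-2-yl)-6-{[tri(propan-2-yl)silyl]oxy}-2,3-dihydro-1-benzofuran-5-yl]ethan-1-one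
Conditions: iPr3SiCl (1.2 equiv), imidazole, DMAP (cat.), DMF, 40 °C
Reagents that add atoms: chlorotri(propan-2-yl)silane, CC(C)[Si](Cl)(C(C)C)C(C)C
Why: Imidazole-mediated silylation should take only the phenol and leave the hindered tertiary alcohol and the ketone alone, and it is placed after ring closure because the phenol that becomes O1 had to be free, giving a fluoride-labile donor group on the oxygen para to C3a.

Step 7
Reactants: 9 1-[(2R)-2-(2-hydroxypropan-2-yl)-6-{[tri(propan-2-yl)silyl]oxy}-2,3-dihydro-1-benzofuran-5-yl]ethan-1-one; 10 di-tert-butyl dicarbonate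
Product: 11 tert-butyl 2-[(2R)-5-acetyl-6-{[tri(propan-2-yl)silyl]oxy}-2,3-dihydro-1-benzofuran-2-yl]propan-2-yl carbonate
Conditions: 10 (3 equiv), DMAP (1 equiv), MeCN, 40 °C
Reagents that add atoms: none
Why: DMAP-catalysed acylation of the tertiary alcohol by the dicarbonate should give the mixed carbonate without a strong base that would enolise the aryl methyl ketone.

Step 8
Reactants: 11 tert-butyl 2-[(2R)-5-acetyl-6-{[tri(propan-2-yl)silyl]oxy}-2,3-dihydro-1-benzofuran-2-yl]propan-2-yl carbonate
Product: 12 cis-fused cyclic carbonate, (2R,3S): 5-acetyl-6-{[tri(propan-2-yl)silyl]oxy}-2,3-dihydro-1-benzofuran in which the C3 oxygen and the oxygen of the C2 C(CH3)2 group are joined by a carbonyl group (4,4-dimethyl-1,3-dioxan-2-one ring fused across C2–C3)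
Conditions: graphite anode, Pt cathode, undivided cell, constant current (ca. 2.2 F/mol), nBu4NPF6 (0.1 M), 2,6-lutidine (2 equiv), CH2Cl2/(CF3)2CHOH 4:1, 0 °C
Reagents that add atoms: none
Why: Proposed new method: one-electron oxidation of ring A at the anode gives an arene radical cation whose C3–H is acidified; loss of that proton to 2,6-lutidine and a second electron transfer give the C3 cation, delocalised onto O1 (on C7a, ortho to C3a) and onto the C6 silyloxy oxygen (para to C3a), and the carbonyl oxygen of the tert-butyl carbonate captures it, after which the tert-butyl group leaves as 2-methylpropene while H2 forms at the cathode. The closest known reaction types are anodic benzylic acyloxylation of alkoxyarenes and quinone-mediated benzylic cation cyclisations onto tethered carbonates and carbamates. The 1,3-dioxan-2-one ring closes in a 6-exo-trig mode, the C3=C3a bond of the oxocarbenium form staying outside the new ring. The new C3 stereocentre is controlled by C2: the O–C(=O)–O tether hangs from the C2 side chain and can reach C3 only on its own face, so the ring fusion must be cis, which is the contra-steric (2R,3S) arrangement. Site selectivity is secured because C3–H2 is the only benzylic sp3 C–H on ring A. Capture must beat loss of the C2 proton (aromatisation to the benzofuran), which the intramolecular six-membered closure, the weak hindered base and the low temperature should secure, while the C5 acetyl group and the new C3–O bond raise the potential of the product and should limit over-oxidation.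

Step 9
Reactants: 12 cis-fused cyclic carbonate, (2R,3S)
Product: 13 1-[(2R,3S)-3-hydroxy-2-(2-hydroxypropan-2-yl)-6-{[tri(propan-2-yl)silyl]oxy}-2,3-dihydro-1-benzofuran-5-yl]ethan-1-one
Conditions: LiOH·H2O (3 equiv), THF/H2O 3:1, 0 °C; then pH 7 phosphate buffer
Reagents that add atoms: none
Why: Carbonate saponification, in which hydroxide adds to the carbonyl group and the ring-opened monoalkyl carbonate loses CO2, breaks no C–O bond at C2 or C3, so both stereocentres are kept, and the hindered aryl silyl ether should survive at 0 °C.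

Step 10
Reactants: 14 3-methylfuran-2(5H)-one
Product: 17 4-methoxybenzyl (2Z)-4-(acetyloxy)-2-methylbut-2-enoate, via potassium hydroxy carboxylate 15 (not isolated), via hydroxy ester 16 (not isolated)
Conditions: KOH (1.0 equiv), MeOH/H2O, rt, then evaporation to dryness; 4-MeOC6H4CH2Cl, nBu4NI (cat.), DMF, rt; then Ac2O, pyridine, DMAP (cat.), 0 °C
Reagents that add atoms: potassium hydroxide, [K+].[OH-]; 4-methoxybenzyl chloride, COc1ccc(CCl)cc1; acetic anhydride, CC(=O)OC(C)=O
Why: Saponification of the butenolide gives the (Z)-hydroxy carboxylate, which is alkylated at the carboxylate (SN2) before the alcohol is acetylated, so the carboxyl group is never activated while the cis hydroxyl is free, relactonisation is avoided and the Z geometry of the lactone is kept.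

Step 11
Reactants: 17 4-methoxybenzyl (2Z)-4-(acetyloxy)-2-methylbut-2-enoate
Product: 18 (2Z)-4-(acetyloxy)-2-methylbut-2-enoic acid
Conditions: CF3CO2H, anisole, CH2Cl2, 0 °C
Reagents that add atoms: none
Why: Acidolysis of the 4-methoxybenzyl ester (SN1 cleavage to the stabilised benzyl cation, trapped by anisole) should free the acid without touching the allylic acetate or the alkene geometry.

Step 12
Reactants: 13 1-[(2R,3S)-3-hydroxy-2-(2-hydroxypropan-2-yl)-6-{[tri(propan-2-yl)silyl]oxy}-2,3-dihydro-1-benzofuran-5-yl]ethan-1-one; 18 (2Z)-4-(acetyloxy)-2-methylbut-2-enoic acid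
Product: 20 (2R,3S)-5-acetyl-2-(2-hydroxypropan-2-yl)-6-{[tri(propan-2-yl)silyl]oxy}-2,3-dihydro-1-benzofuran-3-yl (2Z)-4-(acetyloxy)-2-methylbut-2-enoate, via mixed anhydride 19 (not isolated)
Conditions: 18, 2,4,6-Cl3C6H2COCl, Et3N, toluene, rt; then 13, DMAP, rt
Reagents that add atoms: none
Why: Yamaguchi esterification, in which the mixed anhydride acylates the secondary benzylic alcohol under DMAP catalysis, should leave the far more hindered tertiary alcohol free and keep the Z geometry, and it touches no stereocentre.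

Step 13
Reactants: 20 (2R,3S)-5-acetyl-2-(2-hydroxypropan-2-yl)-6-{[tri(propan-2-yl)silyl]oxy}-2,3-dihydro-1-benzofuran-3-yl (2Z)-4-(acetyloxy)-2-methylbut-2-enoate
Product: 22 (2S,3S)-5-acetyl-2-(prop-1-en-2-yl)-6-{[tri(propan-2-yl)silyl]oxy}-2,3-dihydro-1-benzofuran-3-yl (2Z)-4-(acetyloxy)-2-methylbut-2-enoate, via sulfamate salt 21 (not isolated)
Conditions: methyl N-(triethylammoniosulfonyl)carbamate (Burgess reagent), toluene, 50 °C
Reagents that add atoms: none
Why: Burgess dehydration, in which the tertiary alcohol forms a sulfamate ester that undergoes thermal syn-elimination into one of the six methyl hydrogens, should give the isopropenyl group under neutral conditions that leave the benzylic ester alone (the C2 descriptor changes from R to S only because the priorities change).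

Step 14
Reactants: 22 (2S,3S)-5-acetyl-2-(prop-1-en-2-yl)-6-{[tri(propan-2-yl)silyl]oxy}-2,3-dihydro-1-benzofuran-3-yl (2Z)-4-(acetyloxy)-2-methylbut-2-enoate
Product: 23 (2S,3S)-5-acetyl-6-hydroxy-2-(prop-1-en-2-yl)-2,3-dihydro-1-benzofuran-3-yl (2Z)-4-(acetyloxy)-2-methylbut-2-enoate
Conditions: nBu4NF/AcOH (1:1), THF, 0 °C
Reagents that add atoms: none
Why: Fluoride cleaves the aryl Si–O bond, and the acetic acid buffer protonates the phenoxide at once so that it cannot expel the para-related C3 carboxylate (quinone methide formation) or attack an ester.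

**Compound list**

1 | 2,4-dihydroxyacetophenone | CC(=O)c1ccc(O)cc1O | starting material
2 | 1-(5-bromo-2,4-dihydroxyphenyl)ethan-1-one | CC(=O)c1cc(Br)c(O)cc1O | intermediate
3 | 4-acetyl-6-bromo-1,3-phenylene bis(2,2-dimethylpropanoate) | CC(=O)c1cc(Br)c(OC(=O)C(C)(C)C)cc1OC(=O)C(C)(C)C | intermediate
4 | tributyl(3-methylbut-2-en-1-yl)stannane | CCCC[Sn](CCCC)(CCCC)CC=C(C)C | starting material
5 | 4-acetyl-6-(3-methylbut-2-en-1-yl)-1,3-phenylene bis(2,2-dimethylpropanoate) | CC(=O)c1cc(CC=C(C)C)c(OC(=O)C(C)(C)C)cc1OC(=O)C(C)(C)C | intermediate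
6 | 4-acetyl-6-{[(2S)-3,3-dimethyloxiran-2-yl]methyl}-1,3-phenylene bis(2,2-dimethylpropanoate) | CC(=O)c1cc(C[C@@H]2OC2(C)C)c(OC(=O)C(C)(C)C)cc1OC(=O)C(C)(C)C | intermediate
7 | 1-(5-{[(2S)-3,3-dimethyloxiran-2-yl]methyl}-2,4-dihydroxyphenyl)ethan-1-one (diphenol epoxide, not isolated) | CC(=O)c1cc(C[C@@H]2OC2(C)C)c(O)cc1O | intermediate
8 | 1-[(2R)-6-hydroxy-2-(2-hydroxypropan-2-yl)-2,3-dihydro-1-benzofuran-5-yl]ethan-1-one | CC(C)(O)[C@@H]1Oc2cc(O)c(C(C)=O)cc2C1 | intermediate
9 | 1-[(2R)-2-(2-hydroxypropan-2-yl)-6-{[tri(propan-2-yl)silyl]oxy}-2,3-dihydro-1-benzofuran-5-yl]ethan-1-one | CC(C)(O)[C@@H]1Oc2cc(O[Si](C(C)C)(C(C)C)C(C)C)c(C(C)=O)cc2C1 | intermediate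
10 | di-tert-butyl dicarbonate | CC(C)(C)OC(=O)OC(=O)OC(C)(C)C | starting material
11 | tert-butyl 2-[(2R)-5-acetyl-6-{[tri(propan-2-yl)silyl]oxy}-2,3-dihydro-1-benzofuran-2-yl]propan-2-yl carbonate | CC(C)(OC(=O)OC(C)(C)C)[C@@H]1Oc2cc(O[Si](C(C)C)(C(C)C)C(C)C)c(C(C)=O)cc2C1 | intermediate
12 | cis-fused cyclic carbonate, (2R,3S), of the C3 oxygen and the C2 C(CH3)2 oxygen; 5-acetyl, 6-tri(propan-2-yl)silyloxy | CC1(C)OC(=O)O[C@H]2c3cc(C(C)=O)c(O[Si](C(C)C)(C(C)C)C(C)C)cc3O[C@@H]12 | intermediate
13 | 1-[(2R,3S)-3-hydroxy-2-(2-hydroxypropan-2-yl)-6-{[tri(propan-2-yl)silyl]oxy}-2,3-dihydro-1-benzofuran-5-yl]ethan-1-one | CC(C)(O)[C@@H]1Oc2cc(O[Si](C(C)C)(C(C)C)C(C)C)c(C(C)=O)cc2[C@@H]1O | intermediate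
14 | 3-methylfuran-2(5H)-one | CC1=CCOC1=O | starting material
15 | potassium (2Z)-4-hydroxy-2-methylbut-2-enoate (not isolated) | O=C([O-])/C(C)=C\CO.[K+] | intermediate
16 | 4-methoxybenzyl (2Z)-4-hydroxy-2-methylbut-2-enoate (not isolated) | COc1ccc(COC(=O)/C(C)=C\CO)cc1 | intermediate
17 | 4-methoxybenzyl (2Z)-4-(acetyloxy)-2-methylbut-2-enoate | COc1ccc(COC(=O)/C(C)=C\COC(C)=O)cc1 | intermediate
18 | (2Z)-4-(acetyloxy)-2-methylbut-2-enoic acid | O=C(O)/C(C)=C\COC(C)=O | intermediate
19 | (2Z)-4-(acetyloxy)-2-methylbut-2-enoic 2,4,6-trichlorobenzoic anhydride (not isolated) | O=C(OC(=O)/C(C)=C\COC(C)=O)c1c(Cl)cc(Cl)cc1Cl | intermediate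
20 | (2R,3S)-5-acetyl-2-(2-hydroxypropan-2-yl)-6-{[tri(propan-2-yl)silyl]oxy}-2,3-dihydro-1-benzofuran-3-yl (2Z)-4-(acetyloxy)-2-methylbut-2-enoate | CC(C)(O)[C@@H]1Oc2cc(O[Si](C(C)C)(C(C)C)C(C)C)c(C(C)=O)cc2[C@@H]1OC(=O)/C(C)=C\COC(C)=O | intermediate
21 | triethylammonium salt of the N-(methoxycarbonyl)sulfamate ester of the tertiary alcohol of 20 (not isolated) | COC(=O)[N-]S(=O)(=O)OC(C)(C)[C@@H]1Oc2cc(O[Si](C(C)C)(C(C)C)C(C)C)c(C(C)=O)cc2[C@@H]1OC(=O)/C(C)=C\COC(C)=O.CC[NH+](CC)CC | intermediate
22 | (2S,3S)-5-acetyl-2-(prop-1-en-2-yl)-6-{[tri(propan-2-yl)silyl]oxy}-2,3-dihydro-1-benzofuran-3-yl (2Z)-4-(acetyloxy)-2-methylbut-2-enoate | C=C(C)[C@@H]1Oc2cc(O[Si](C(C)C)(C(C)C)C(C)C)c(C(C)=O)cc2[C@@H]1OC(=O)/C(C)=C\COC(C)=O | intermediate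
23 | (2S,3S)-5-acetyl-6-hydroxy-2-(prop-1-en-2-yl)-2,3-dihydro-1-benzofuran-3-yl (2Z)-4-(acetyloxy)-2-methylbut-2-enoate | C=C(C)[C@@H]1Oc2cc(O)c(C(C)=O)cc2[C@@H]1OC(=O)/C(C)=C\COC(C)=O | target

**Step count.** 14 steps in total. The longest linear sequence is 12 steps (steps 1–9 and 12–14); the acid 18 is made in 2 steps (10–11).

**Steps most likely to fail**

1. Step 8 (the proposed new method). The C3 cation may lose the C2 proton faster than the carbonate closes (aromatisation of ring B), the product may be oxidised further at the anode, or acid formed at the anode may cleave the tert-butyl carbonate before oxidation. The fallback uses known chemistry and replaces arene oxidation by a radical hydrogen transfer; it sets out from 9 and comes back at 12. The tertiary alcohol of 9 is treated with 2,2,2-trifluoroethyl isocyanate (pyridine, CH2Cl2) to give the N-(2,2,2-trifluoroethyl)carbamate F1. Acetyl hypobromite at 0 °C in the dark gives the N-bromocarbamate F2. Visible-light irradiation (CBr4, PhCF3) then starts a Hofmann–Löffler–Freytag-type 1,6-hydrogen atom transfer from C3 to the nitrogen radical, and bromine transfer gives the C3 bromide F3. Ag2CO3 in CH2Cl2 removes the bromide while the carbamate carbonyl oxygen closes from the only face it can reach, giving the cis-fused cyclic iminocarbonate F4. Aqueous acetic acid hydrolyses its C=N bond to give 12.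

2. Step 12. Acylation of the hindered C3 hydroxyl next to the C(CH3)2OH group may be slow, so that the activated acid isomerises from Z to E or cyclises back to the butenolide with transfer of its acetyl group. The fallback builds the alkene on the substrate; it sets out from 13 and comes back at 20. The C3 hydroxyl of 13 is esterified with the geometrically inert 2-(diphenoxyphosphoryl)propanoic acid (DCC, DMAP, CH2Cl2) to give the 2-(diphenoxyphosphoryl)propanoate F5, a mixture of epimers at the phosphorus-bearing carbon. A Z-selective Horner–Wadsworth–Emmons olefination of the diaryl phosphonate (Ando type) with 2-oxoethyl acetate (NaI, 1,8-diazabicyclo[5.4.0]undec-7-ene, THF, −78 to 0 °C) then gives 20.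

3. Step 13. The tertiary sulfamate may ionise and eliminate towards C2, or the benzylic C3 ester may be lost on warming. The fallback moves the dehydration ahead of the esterification, so that no benzylic ester is present when the alkene is made; it sets out from 13 and comes back at 22. The C3 hydroxyl of 13 is silylated (Et3SiCl, imidazole, DMF) to give the C3 triethylsilyl ether F6. Burgess dehydration gives the 2-isopropenyl triethylsilyl ether F7. HF·pyridine in THF/pyridine at 0 °C removes the alkyl triethylsilyl group, while the hindered aryl silyl ether should stay, giving the cis 3-hydroxy-2-isopropenyl compound F8. Yamaguchi esterification of F8 with 18, now at a less hindered alcohol, gives 22.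

**Further compounds**

F1 | step 8 | 2-[(2R)-5-acetyl-6-{[tri(propan-2-yl)silyl]oxy}-2,3-dihydro-1-benzofuran-2-yl]propan-2-yl N-(2,2,2-trifluoroethyl)carbamate | CC(C)(OC(=O)NCC(F)(F)F)[C@@H]1Oc2cc(O[Si](C(C)C)(C(C)C)C(C)C)c(C(C)=O)cc2C1
F2 | step 8 | N-bromo derivative of F1 | CC(C)(OC(=O)N(Br)CC(F)(F)F)[C@@H]1Oc2cc(O[Si](C(C)C)(C(C)C)C(C)C)c(C(C)=O)cc2C1
F3 | step 8 | 3-bromo derivative of F1 (C2 unchanged, both C3 epimers possible) | CC(C)(OC(=O)NCC(F)(F)F)[C@@H]1Oc2cc(O[Si](C(C)C)(C(C)C)C(C)C)c(C(C)=O)cc2C1Br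
F4 | step 8 | cis-fused cyclic iminocarbonate, (2R,3S), the N-(2,2,2-trifluoroethyl)imino analogue of 12 | CC1(C)OC(=NCC(F)(F)F)O[C@H]2c3cc(C(C)=O)c(O[Si](C(C)C)(C(C)C)C(C)C)cc3O[C@@H]12
F5 | step 12 | (2R,3S)-5-acetyl-2-(2-hydroxypropan-2-yl)-6-{[tri(propan-2-yl)silyl]oxy}-2,3-dihydro-1-benzofuran-3-yl 2-(diphenoxyphosphoryl)propanoate (epimers at the phosphorus-bearing carbon) | CC(C)(O)[C@@H]1Oc2cc(O[Si](C(C)C)(C(C)C)C(C)C)c(C(C)=O)cc2[C@@H]1OC(=O)C(C)P(=O)(Oc3ccccc3)Oc4ccccc4
F6 | step 13 | 1-[(2R,3S)-2-(2-hydroxypropan-2-yl)-3-[(triethylsilyl)oxy]-6-{[tri(propan-2-yl)silyl]oxy}-2,3-dihydro-1-benzofuran-5-yl]ethan-1-one | CC(C)(O)[C@@H]1Oc2cc(O[Si](C(C)C)(C(C)C)C(C)C)c(C(C)=O)cc2[C@@H]1O[Si](CC)(CC)CC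
F7 | step 13 | 1-[(2S,3S)-2-(prop-1-en-2-yl)-3-[(triethylsilyl)oxy]-6-{[tri(propan-2-yl)silyl]oxy}-2,3-dihydro-1-benzofuran-5-yl]ethan-1-one | C=C(C)[C@@H]1Oc2cc(O[Si](C(C)C)(C(C)C)C(C)C)c(C(C)=O)cc2[C@@H]1O[Si](CC)(CC)CC
F8 | step 13 | 1-[(2S,3S)-3-hydroxy-2-(prop-1-en-2-yl)-6-{[tri(propan-2-yl)silyl]oxy}-2,3-dihydro-1-benzofuran-5-yl]ethan-1-one | C=C(C)[C@@H]1Oc2cc(O[Si](C(C)C)(C(C)C)C(C)C)c(C(C)=O)cc2[C@@H]1O
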